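The oxolane ring (O1, C2 to C5) is cut into two pieces: the C2=C3 bond of an (E)-stilbene that already carries both trans-dihydrobenzofurans, and the triad O1–C5–C4, held as an α-aryl-α-diazoketone. One-electron oxidation of the stilbene starts a formal (3+2) annulation in which diazo carbon C4 bonds to C3, N2 leaves and ketone oxygen O1 closes on C2. The step exploits the para oxygen of phenyl ring A on C2: it makes C3 the reactive alkene terminus and C2 the cation that O1 traps, whereas ring B on C3 has only meta oxygens. Syn hydrogenation of the 2,3-dihydrofuran (C4) and acid equilibration (C5) complete the ring.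

Key step: step 17

Labels:
- Oxolane atoms are O1, C2 (bears ring A, 4-oxyphenyl), C3 (bears ring B), C4 (bears ring C, 3,5-dioxyphenyl) and C5 (bears ring D, 4-oxyphenyl).
- Unit P is the 2,3-dihydrobenzofuran whose benzo ring is ring B. Its stereocentres are P2 and P3, the oxolane sits on P4 and an oxygen on P6.
- Unit Q is the 2,3-dihydrobenzofuran whose benzo ring is ring E. Its stereocentres are Q2 and Q3, it is bonded through Q5 to P3, and it carries an oxygen on Q7.
- Target configuration: P2 S, P3 S, Q2 R, Q3 R, C2 R, C3 S, C4 R, C5 S. Bn = benzyl.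

Assumption 1: the SMILES defines the target, so unit Q is joined to P3 through Q5 and carries its free hydroxyl on Q7.
Assumption 2: Rh2(R-PTAD)4 is taken to give the Q3 R series and Rh2(S-PTAD)4 the P3 S series; both catalysts are commercial, so they are exchanged if the sense of induction proves opposite.

Step 1
Reactants: 1 5-bromo-2,3-dihydroxybenzaldehyde; 2 4-(benzyloxy)benzyl chloride
Product: 4 3-benzyloxy-2-{[4-(benzyloxy)phenyl]methoxy}-5-bromobenzaldehyde, via sodium phenolate 3 (not isolated)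
Conditions: NaH (2.2 equiv), DMF, 0 °C; BnBr (1.0 equiv), rt; then 2 (1.2 equiv), 60 °C
Reagents that add atoms: benzyl bromide BrCc1ccccc1
Why: Williamson ether synthesis on the catechol dianion, in which the 3-oxide, not tied up by conjugation and chelation with the formyl group, takes the single equivalent of benzyl bromide first and the remaining 2-oxide then takes the second halide.

Step 2
Reactants: 4 3-benzyloxy-2-{[4-(benzyloxy)phenyl]methoxy}-5-bromobenzaldehyde; 5 1,3-bis(benzyloxy)-5-bromobenzene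
Product: 7 [3,5-bis(benzyloxy)phenyl](3-benzyloxy-2-{[4-(benzyloxy)phenyl]methoxy}-5-bromophenyl)methanol (racemic), via aryllithium 6 (not isolated)
Conditions: 5, n-BuLi, THF, −78 °C; then 4, −78 to 0 °C; H2O quench
Reagents that add atoms: none
Why: Bromine–lithium exchange followed by 1,2-addition of the aryllithium to the aldehyde, which at −78 °C is faster than exchange with the aryl bromide of 4, and the racemic carbinol centre is erased in step 3.

Step 3
Reactants: 7 diaryl carbinol
Product: 8 [3,5-bis(benzyloxy)phenyl](3-benzyloxy-2-{[4-(benzyloxy)phenyl]methoxy}-5-bromophenyl)methanone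
Conditions: Dess–Martin periodinane, CH2Cl2, rt
Reagents that add atoms: none
Why: Dess–Martin oxidation of a diaryl carbinol under near-neutral conditions that leave benzyl ethers and the aryl bromide untouched.

Step 4
Reactants: 8 diaryl ketone
Product: 9 hydrazone of 8 (E/Z mixture)
Conditions: N2H4·H2O, AcOH (cat.), EtOH, 80 °C
Reagents that add atoms: hydrazine NN
Why: Acid-catalysed hydrazone formation on a benzophenone that has only one ortho substituent next to the carbonyl group.

Step 5
Reactants: 9 hydrazone of 8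
Product: 11 (2S,3R)-7-benzyloxy-2-(4-benzyloxyphenyl)-3-[3,5-bis(benzyloxy)phenyl]-5-bromo-2,3-dihydrobenzofuran (cis; unit Q), via diaryldiazomethane 10 (not isolated)
Conditions: MnO2, CH2Cl2, rt, filtration; Rh2(R-PTAD)4 (1 mol %), CH2Cl2, 0 °C
Reagents that add atoms: none
Why: Hydrazone oxidation to the diazo compound and enantioselective intramolecular 1,5 C–H insertion of the donor/donor rhodium carbene into the ArCH2–O methylene, in which the chiral carboxylate ligands set Q3 as R and the concerted insertion gives the cis ring (Q2 S).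

Step 6
Reactants: 5 1,3-bis(benzyloxy)-5-bromobenzene
Product: 12 2,4-bis(benzyloxy)-6-bromobenzaldehyde
Conditions: POCl3, DMF, 0 to 80 °C; then H2O
Reagents that add atoms: N,N-dimethylformamide CN(C)C=O; water O
Why: Vilsmeier–Haack formylation at the position para to one benzyloxy group and ortho to the other, the site between the two ethers being the more hindered one.

Step 7
Reactants: 12 2,4-bis(benzyloxy)-6-bromobenzaldehyde
Product: 13 4-benzyloxy-2-bromo-6-hydroxybenzaldehyde
Conditions: MgBr2·OEt2, toluene–Et2O, 80 °C; then H2O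
Reagents that add atoms: none
Why: Chelation-controlled Lewis acid ether cleavage, in which MgBr2 bridges the formyl oxygen and only the ortho benzyloxy oxygen so that bromide removes that benzyl group alone.

Step 8
Reactants: 13 4-benzyloxy-2-bromo-6-hydroxybenzaldehyde; 2 4-(benzyloxy)benzyl chloride
Product: 14 4-benzyloxy-2-{[4-(benzyloxy)phenyl]methoxy}-6-bromobenzaldehyde
Conditions: K2CO3, DMF, 60 °C
Reagents that add atoms: none
Why: Williamson ether synthesis of the only free phenol with a reactive benzylic chloride.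

Step 9
Reactants: 11 cis unit Q bromide; 14 4-benzyloxy-2-{[4-(benzyloxy)phenyl]methoxy}-6-bromobenzaldehyde
Product: 16 (4-benzyloxy-2-{[4-(benzyloxy)phenyl]methoxy}-6-bromophenyl)[(2S,3R)-7-benzyloxy-2-(4-benzyloxyphenyl)-3-[3,5-bis(benzyloxy)phenyl]-2,3-dihydrobenzofuran-5-yl]methanol (both carbinol epimers), via aryllithium 15 (not isolated)
Conditions: 11, n-BuLi, THF, −78 °C; then 14, −78 to 0 °C; H2O quench
Reagents that add atoms: none
Why: Bromine–lithium exchange at Q5 and 1,2-addition to the aldehyde, which outruns exchange with the bromide of 14 at low temperature, and the unselective carbinol centre is erased in step 10.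

Step 10
Reactants: 16 carbinol
Product: 17 (4-benzyloxy-2-{[4-(benzyloxy)phenyl]methoxy}-6-bromophenyl)[(2S,3R)-7-benzyloxy-2-(4-benzyloxyphenyl)-3-[3,5-bis(benzyloxy)phenyl]-2,3-dihydrobenzofuran-5-yl]methanone
Conditions: Dess–Martin periodinane, CH2Cl2, rt
Reagents that add atoms: none
Why: Dess–Martin oxidation, which tolerates steric crowding at a diaryl carbinol and does not touch Q2 or Q3.

Step 11
Reactants: 17 diaryl ketone
Product: 18 hydrazone of 17 (E/Z mixture)
Conditions: N2H4·H2O (excess), N2H4·HCl (cat.), n-BuOH, 120 °C, sealed tube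
Reagents that add atoms: hydrazine NN
Why: Hydrazone formation under forcing buffered conditions, in which the small α-effect nucleophile should still reach a carbonyl group that is twisted away from the doubly ortho-substituted ring B and is flanked on its other side by the unhindered ring E.

Step 12
Reactants: 18 hydrazone of 17
Product: 20 (2R,3S)-6-benzyloxy-2-(4-benzyloxyphenyl)-4-bromo-3-{(2S,3R)-7-benzyloxy-2-(4-benzyloxyphenyl)-3-[3,5-bis(benzyloxy)phenyl]-2,3-dihydrobenzofuran-5-yl}-2,3-dihydrobenzofuran (both rings cis), via diaryldiazomethane 19 (not isolated)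
Conditions: MnO2, CH2Cl2, rt, filtration; Rh2(S-PTAD)4 (1 mol %), CH2Cl2, 0 °C
Reagents that add atoms: none
Why: Hydrazone oxidation and enantioselective intramolecular 1,5 C–H insertion of the donor/donor rhodium carbene, in which the enantiomeric catalyst overrides the remote unit Q and sets P3 as S with the cis ring (P2 R).

Step 13
Reactants: 20 cis,cis bromide
Product: 21 (2S,3S)-6-benzyloxy-2-(4-benzyloxyphenyl)-4-bromo-3-{(2R,3R)-7-benzyloxy-2-(4-benzyloxyphenyl)-3-[3,5-bis(benzyloxy)phenyl]-2,3-dihydrobenzofuran-5-yl}-2,3-dihydrobenzofuran (both rings trans)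
Conditions: TFA, CH2Cl2, 0 °C to rt
Reagents that add atoms: none
Why: Acid-mediated thermodynamic epimerisation, in which reversible ionisation of each C2–O bond to a 4-benzyloxybenzyl cation and reclosure gives the more stable trans rings, inverting P2 to S and Q2 to R while P3 and Q3 are untouched.

Step 14
Reactants: 21 trans,trans bromide; 22 4-(benzyloxy)styrene
Product: 23 (2S,3S)-6-benzyloxy-2-(4-benzyloxyphenyl)-4-[(E)-2-(4-benzyloxyphenyl)ethenyl]-3-{(2R,3R)-7-benzyloxy-2-(4-benzyloxyphenyl)-3-[3,5-bis(benzyloxy)phenyl]-2,3-dihydrobenzofuran-5-yl}-2,3-dihydrobenzofuran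
Conditions: Pd2(dba)3, P(tBu)3·HBF4, Cy2NMe, 1,4-dioxane, 100 °C
Reagents that add atoms: none
Why: Heck reaction, in which the bulky electron-rich phosphine allows oxidative addition of the hindered electron-rich aryl bromide to zerovalent palladium and syn insertion followed by syn β-hydride elimination gives the E-stilbene.

Step 15
Reactants: 24 4'-(benzyloxy)acetophenone; 5 1,3-bis(benzyloxy)-5-bromobenzene
Product: 25 1-[4-(benzyloxy)phenyl]-2-[3,5-bis(benzyloxy)phenyl]ethan-1-one
Conditions: Pd2(dba)3, Xantphos, NaOtBu, toluene, 80 °C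
Reagents that add atoms: none
Why: Palladium-catalysed α-arylation of a methyl ketone enolate, which stops at monoarylation because the more acidic product is stored as its hindered enolate.

Step 16
Reactants: 25 deoxybenzoin
Product: 26 1-[4-(benzyloxy)phenyl]-2-[3,5-bis(benzyloxy)phenyl]-2-diazoethan-1-one
Conditions: p-ABSA, DBU, MeCN, 0 °C to rt
Reagents that add atoms: 4-acetamidobenzenesulfonyl azide CC(=O)Nc1ccc(cc1)S(=O)(=O)N=[N+]=[N-]
Why: Regitz diazo transfer to a benzylic ketone methylene that is acidic enough for DBU.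

Step 17
Reactants: 23 stilbene; 26 α-aryl-α-diazoketone
Product: 27 (2R,3R)-2,5-bis(4-benzyloxyphenyl)-4-[3,5-bis(benzyloxy)phenyl]-3-(unit P-4-yl)-2,3-dihydrofuran (2,3-trans; unit P and unit Q as in 23)
Conditions: 26 (2.5 equiv, slow addition), (4-BrC6H4)3N·SbCl6 (20 mol %), 2,6-di-tert-butylpyridine, CH2Cl2, −20 °C, dark; Et3N quench
Reagents that add atoms: none
Why: Proposed new method: the aminium salt removes one electron from the stilbene, the most easily oxidised π-system of 23, the nucleophilic diazo carbon C4 of 26 adds to C3 of the radical cation, N2 is lost, and the resulting C2 cation/C4 α-keto radical collapses by attack of ketone oxygen O1 on C2 to the radical cation of 27, which is reduced by the triarylamine or by fresh 23 so that the hole is passed on (initial oxidation of 26 instead would lead through an electrophilic C4 to the same bonds). The closest known reaction type is the aminium-salt or photoredox catalysed radical-cation cyclopropanation of stilbenes and anethole-type alkenes with diazo esters; the disubstituted α-aryl-α-diazoketone and closure through oxygen are the new elements, and any donor–acceptor cyclopropane formed by C-closure should reopen at its C2–C4 bond and end as 27 (Cloke–Wilson rearrangement). The only ring closed, the dihydrofuran, forms by 5-exo-trig attack of O1 on the quinoid 4-benzyloxybenzyl cation (enolendo with respect to O1–C5=C4). C3 is set by the substrate: in the favoured s-trans rotamer of the styryl group (C3–H turned towards P3) ring E on P3 covers one face of C3, so 26 should arrive from the other face and give the required configuration (R in 27, S in 29 after the change of priorities), and C2 (R) is set in the suprafacial ring closure, which keeps ring A trans to the much larger ring B. Regioselectivity (C4 to C3, O1 to C2) follows from the para-benzyloxy group of ring A, which stabilises charge at C2 only, chemoselectivity over the isolated benzyloxyarenes follows from the lower oxidation potential of the conjugated stilbene, and the hindered pyridine keeps the medium free of acid that would hydrolyse 27 or cyclise 23.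

Step 18
Reactants: 27 dihydrofuran
Product: 28 C5 epimer of the target (oxolane C2 R, C3 S, C4 R, C5 R; rings B, C and D cis to one another, ring A trans to ring B)
Conditions: H2 (5 bar), Pd(OH)2/C, THF–MeOH, rt
Reagents that add atoms: none
Why: Heterogeneous syn hydrogenation together with hydrogenolysis of the ten benzyl ethers, in which the C4=C5 bond, a cyclic cis-stilbene of the kind that palladium catalysts reduce to cis-diaryl products, should bind the metal on the face opposite to the very large ring B on the adjacent C3, setting C4 as R and C5 as R, while the endocyclic secondary benzylic C–O bonds are cleaved far more slowly than primary O-benzyl groups.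

Step 19
Reactants: 28 C5 epimer of the target
Product: 29 target
Conditions: HCO2H (cat.), MeCN–H2O, 40 °C
Reagents that add atoms: none
Why: Thermodynamic epimerisation by reversible SN1 ring opening, in which mild acid ionises the C5–O1 bond to a 4-hydroxybenzyl cation (protonated quinone methide) and reclosure places ring D trans to ring C and sets C5 as S, while C3 and C4 cannot ionise and the other O-benzylic centres (C2, P2, Q2) already hold their favoured trans arrangement.

Compound list
1 | 5-bromo-2,3-dihydroxybenzaldehyde | O=Cc1cc(Br)cc(O)c1O | starting material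
2 | 4-(benzyloxy)benzyl chloride | ClCc1ccc(OCc2ccccc2)cc1 | starting material
3 | sodium 2-benzyloxy-4-bromo-6-formylphenolate | O=Cc1cc(Br)cc(OCc2ccccc2)c1[O-].[Na+] | intermediate
4 | 3-benzyloxy-2-{[4-(benzyloxy)phenyl]methoxy}-5-bromobenzaldehyde | O=Cc1cc(Br)cc(OCc2ccccc2)c1OCc1ccc(OCc2ccccc2)cc1 | intermediate
5 | 1,3-bis(benzyloxy)-5-bromobenzene | Brc1cc(OCc2ccccc2)cc(OCc2ccccc2)c1 | starting material
6 | [3,5-bis(benzyloxy)phenyl]lithium | [Li]c1cc(OCc2ccccc2)cc(OCc2ccccc2)c1 | intermediate
7 | [3,5-bis(benzyloxy)phenyl](3-benzyloxy-2-{[4-(benzyloxy)phenyl]methoxy}-5-bromophenyl)methanol (racemic) | OC(c1cc(OCc2ccccc2)cc(OCc2ccccc2)c1)c1cc(Br)cc(OCc2ccccc2)c1OCc1ccc(OCc2ccccc2)cc1 | intermediate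
8 | [3,5-bis(benzyloxy)phenyl](3-benzyloxy-2-{[4-(benzyloxy)phenyl]methoxy}-5-bromophenyl)methanone | O=C(c1cc(OCc2ccccc2)cc(OCc2ccccc2)c1)c1cc(Br)cc(OCc2ccccc2)c1OCc1ccc(OCc2ccccc2)cc1 | intermediate
9 | hydrazone of 8 (E/Z mixture) | NN=C(c1cc(OCc2ccccc2)cc(OCc2ccccc2)c1)c1cc(Br)cc(OCc2ccccc2)c1OCc1ccc(OCc2ccccc2)cc1 | intermediate
10 | diaryldiazomethane from 9 | [N-]=[N+]=C(c1cc(OCc2ccccc2)cc(OCc2ccccc2)c1)c1cc(Br)cc(OCc2ccccc2)c1OCc1ccc(OCc2ccccc2)cc1 | intermediate
11 | (2S,3R)-7-benzyloxy-2-(4-benzyloxyphenyl)-3-[3,5-bis(benzyloxy)phenyl]-5-bromo-2,3-dihydrobenzofuran (cis) | Brc1cc(OCc3ccccc3)c2c(c1)[C@@H](c1cc(OCc3ccccc3)cc(OCc3ccccc3)c1)[C@@H](c1ccc(OCc3ccccc3)cc1)O2 | intermediate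
12 | 2,4-bis(benzyloxy)-6-bromobenzaldehyde | O=Cc1c(Br)cc(OCc2ccccc2)cc1OCc1ccccc1 | intermediate
13 | 4-benzyloxy-2-bromo-6-hydroxybenzaldehyde | O=Cc1c(Br)cc(OCc2ccccc2)cc1O | intermediate
14 | 4-benzyloxy-2-{[4-(benzyloxy)phenyl]methoxy}-6-bromobenzaldehyde | O=Cc1c(Br)cc(OCc2ccccc2)cc1OCc1ccc(OCc2ccccc2)cc1 | intermediate
15 | Q5-lithio derivative of 11 | [Li]c1cc(OCc3ccccc3)c2c(c1)[C@@H](c1cc(OCc3ccccc3)cc(OCc3ccccc3)c1)[C@@H](c1ccc(OCc3ccccc3)cc1)O2 | intermediate
16 | diaryl carbinol from 14 and 15 (Q2 S, Q3 R; both carbinol epimers) | OC(c1c(Br)cc(OCc2ccccc2)cc1OCc1ccc(OCc2ccccc2)cc1)c1cc(OCc3ccccc3)c2c(c1)[C@@H](c1cc(OCc3ccccc3)cc(OCc3ccccc3)c1)[C@@H](c1ccc(OCc3ccccc3)cc1)O2 | intermediate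
17 | diaryl ketone from 16 (Q2 S, Q3 R) | O=C(c1c(Br)cc(OCc2ccccc2)cc1OCc1ccc(OCc2ccccc2)cc1)c1cc(OCc3ccccc3)c2c(c1)[C@@H](c1cc(OCc3ccccc3)cc(OCc3ccccc3)c1)[C@@H](c1ccc(OCc3ccccc3)cc1)O2 | intermediate
18 | hydrazone of 17 (E/Z mixture) | NN=C(c1c(Br)cc(OCc2ccccc2)cc1OCc1ccc(OCc2ccccc2)cc1)c1cc(OCc3ccccc3)c2c(c1)[C@@H](c1cc(OCc3ccccc3)cc(OCc3ccccc3)c1)[C@@H](c1ccc(OCc3ccccc3)cc1)O2 | intermediate
19 | diaryldiazomethane from 18 | [N-]=[N+]=C(c1c(Br)cc(OCc2ccccc2)cc1OCc1ccc(OCc2ccccc2)cc1)c1cc(OCc3ccccc3)c2c(c1)[C@@H](c1cc(OCc3ccccc3)cc(OCc3ccccc3)c1)[C@@H](c1ccc(OCc3ccccc3)cc1)O2 | intermediate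
20 | cis,cis P4-bromide (P2 R, P3 S, Q2 S, Q3 R) | c1ccccc1COc1ccc([C@@H]2Oc3cc(OCc4ccccc4)cc(Br)c3[C@@H]2c2cc(OCc4ccccc4)c3c(c2)[C@@H](c2cc(OCc4ccccc4)cc(OCc4ccccc4)c2)[C@@H](c2ccc(OCc4ccccc4)cc2)O3)cc1 | intermediate
21 | trans,trans P4-bromide (P2 S, P3 S, Q2 R, Q3 R) | c1ccccc1COc1ccc([C@H]2Oc3cc(OCc4ccccc4)cc(Br)c3[C@@H]2c2cc(OCc4ccccc4)c3c(c2)[C@@H](c2cc(OCc4ccccc4)cc(OCc4ccccc4)c2)[C@H](c2ccc(OCc4ccccc4)cc2)O3)cc1 | intermediate
22 | 4-(benzyloxy)styrene | C=Cc1ccc(OCc2ccccc2)cc1 | starting material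
23 | hepta-O-benzyl (E)-stilbene (P2 S, P3 S, Q2 R, Q3 R) | c1ccccc1COc1ccc([C@H]2Oc3cc(OCc4ccccc4)cc(/C=C/c4ccc(OCc5ccccc5)cc4)c3[C@@H]2c2cc(OCc4ccccc4)c3c(c2)[C@@H](c2cc(OCc4ccccc4)cc(OCc4ccccc4)c2)[C@H](c2ccc(OCc4ccccc4)cc2)O3)cc1 | intermediate
24 | 4'-(benzyloxy)acetophenone | CC(=O)c1ccc(OCc2ccccc2)cc1 | starting material
25 | 1-[4-(benzyloxy)phenyl]-2-[3,5-bis(benzyloxy)phenyl]ethan-1-one | O=C(Cc1cc(OCc2ccccc2)cc(OCc2ccccc2)c1)c1ccc(OCc2ccccc2)cc1 | intermediate
26 | 1-[4-(benzyloxy)phenyl]-2-[3,5-bis(benzyloxy)phenyl]-2-diazoethan-1-one | [N-]=[N+]=C(C(=O)c1ccc(OCc2ccccc2)cc1)c1cc(OCc2ccccc2)cc(OCc2ccccc2)c1 | intermediate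
27 | deca-O-benzyl (2R,3R)-2,3-dihydrofuran (2,3-trans; P2 S, P3 S, Q2 R, Q3 R) | c1ccccc1COc1ccc([C@H]2Oc3cc(OCc4ccccc4)cc([C@@H]4C(c5cc(OCc6ccccc6)cc(OCc6ccccc6)c5)=C(c5ccc(OCc6ccccc6)cc5)O[C@H]4c4ccc(OCc5ccccc5)cc4)c3[C@@H]2c2cc(OCc4ccccc4)c3c(c2)[C@@H](c2cc(OCc4ccccc4)cc(OCc4ccccc4)c2)[C@H](c2ccc(OCc4ccccc4)cc2)O3)cc1 | intermediate
28 | C5 epimer of the target (C2 R, C3 S, C4 R, C5 R) | Oc1ccc([C@H]2Oc3cc(O)cc([C@@H]4[C@H](c5cc(O)cc(O)c5)[C@H](c5ccc(O)cc5)O[C@H]4c4ccc(O)cc4)c3[C@@H]2c2cc(O)c3c(c2)[C@@H](c2cc(O)cc(O)c2)[C@H](c2ccc(O)cc2)O3)cc1 | intermediate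
29 | target (P2 S, P3 S, Q2 R, Q3 R, C2 R, C3 S, C4 R, C5 S) | Oc1ccc([C@H]2Oc3cc(O)cc([C@@H]4[C@H](c5cc(O)cc(O)c5)[C@@H](c5ccc(O)cc5)O[C@H]4c4ccc(O)cc4)c3[C@@H]2c2cc(O)c3c(c2)[C@@H](c2cc(O)cc(O)c2)[C@H](c2ccc(O)cc2)O3)cc1 | target

Total step count: 19. Longest linear sequence: 14 steps (1 to 5, 9 to 14, 17 to 19).

Steps most likely to fail

Step 17.
- The hindered diazo carbon may add too slowly to the hindered C3, so that the diazoketone is consumed by the oxidant.
- The product may be oxidised further and lose the hydrogens on C2 and C3, which aromatises it to the furan.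
- Shielding by ring E may be incomplete, which would give poor facial selectivity at C3.
- The fallback sets out from 25 and 23 and reverses the initiation. Ketone 25 is brominated (CuBr2, EtOAc–CHCl3, reflux) to 2-bromo-1-[4-(benzyloxy)phenyl]-2-[3,5-bis(benzyloxy)phenyl]ethan-1-one F1.
- F1 and 23 are then joined by the known visible-light radical–polar crossover annulation of α-halo ketones with styrenes (fac-Ir(ppy)3, 2,6-lutidine, MeCN–CH2Cl2, blue LED).
- In that reaction, reductive cleavage of the C–Br bond gives the α-keto radical at C4. Addition to C3, oxidation of the C2 radical to the cation, closure by O1 and loss of the C4 proton bring the route back at 27.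

Step 18.
- Uptake of hydrogen at the tetrasubstituted C4=C5 bond may be so slow that hydrogenolysis of the ring C–O bonds overtakes it.
- Adsorption may not distinguish the two faces well enough.
- The fallback sets out from 27 and separates the two tasks. A radical hydrogenation by metal-hydride hydrogen atom transfer (Mn(dpm)3, PhSiH3, tBuOOH, iPrOH–CH2Cl2) delivers hydrogen to C4 from the face away from ring B and then to the C5 radical. This should give the deca-O-benzyl ether of the target's C5 epimer, F2.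
- A mild hydrogenolysis (H2, 1 atm, Pd/C, EtOAc–MeOH) then brings the route back at 28.

Step 11.
- Condensation at the doubly ortho-substituted ketone may stay incomplete.
- Under forcing conditions the hydrazone nitrogen may attack the neighbouring C–Br position.
- The fallback sets out from 17 and avoids the carbene altogether. The phosphazene base P4-t-Bu (toluene, 100 °C) deprotonates the ArCH2–O methylene, which adds to the ketone. Loss of water gives 6-benzyloxy-2-(4-benzyloxyphenyl)-4-bromo-3-(unit Q-5-yl)benzofuran F3.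
- Ionic hydrogenation (Et3SiH, TFA, CH2Cl2) reduces the furan ring to the trans-dihydrobenzofuran and at the same time epimerises Q2.
- The two trans diastereomers are separable because unit Q is enantiopure, so they are parted by chromatography and the route comes back at 21.

Further compounds
F1 | step 17 | 2-bromo-1-[4-(benzyloxy)phenyl]-2-[3,5-bis(benzyloxy)phenyl]ethan-1-one (racemic) | O=C(C(Br)c1cc(OCc2ccccc2)cc(OCc2ccccc2)c1)c1ccc(OCc2ccccc2)cc1
F2 | step 18 | deca-O-benzyl ether of the target's C5 epimer (C2 R, C3 S, C4 R, C5 R) | c1ccccc1COc1ccc([C@H]2Oc3cc(OCc4ccccc4)cc([C@@H]4[C@H](c5cc(OCc6ccccc6)cc(OCc6ccccc6)c5)[C@H](c5ccc(OCc6ccccc6)cc5)O[C@H]4c4ccc(OCc5ccccc5)cc4)c3[C@@H]2c2cc(OCc4ccccc4)c3c(c2)[C@@H](c2cc(OCc4ccccc4)cc(OCc4ccccc4)c2)[C@H](c2ccc(OCc4ccccc4)cc2)O3)cc1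
F3 | step 11 | 6-benzyloxy-2-(4-benzyloxyphenyl)-4-bromo-3-(unit Q-5-yl)benzofuran (Q2 S, Q3 R) | c1ccccc1COc1ccc(-c2oc3cc(OCc4ccccc4)cc(Br)c3c2-c2cc(OCc4ccccc4)c3c(c2)[C@@H](c2cc(OCc4ccccc4)cc(OCc4ccccc4)c2)[C@@H](c2ccc(OCc4ccccc4)cc2)O3)cc1
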